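**Retrosynthetic overview**
1. Target ⇐ phenol 22 + angelic acid; the aryl angelate goes on last because it is the most labile ester and its Z alkene isomerises easily. 22 ⇐ epoxide 16, whose three oxygens are masked orthogonally (phenol O-allyl, benzylic OTBS, side-chain OPMB) and are freed and acylated one at a time.
2. 16 ⇐ diol 14 by closing the oxirane (tertiary alkoxide onto a primary tosylate); this is the only ring formed after the key step.
3. Key disconnection: the bond between the benzene carbon ortho to the phenol oxygen and the fully substituted oxirane carbon. 14 ⇐ aryl boronic ester 10 + oxiranylstannane 4 by Sn–Li exchange, boronate formation, a stereospecific 1,2-shift of the aryl group from boron to carbon driven by opening of the glycidyl oxirane, and C–B oxidation.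
4. Enabling feature: the quaternary carbon carries one oxygen and two CH2–O arms (a 2-arylglycerol core). The target oxirane (O, quaternary C, CH2) is therefore the transposed form of the oxirane of a 2-metallated glycidyl ether: the old ring supplies strain and chirality, and its oxygen becomes the leaving group for the new ring.
5. 4 ⇐ propargyl alcohol (hydrostannation; Sharpless epoxidation sets the oxirane stereocentre); 10 ⇐ 4-bromo-3-hydroxybenzaldehyde. Ring order: benzene bought, first oxirane in step 2, opened in step 8, final oxirane closed in step 9.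

Key step: step 8

Remark: the 2-methylbutanoyl centre in the target SMILES is R, so enantiopure (R)-2-methylbutanoic acid is taken as a purchased starting material. R/S labels at the oxirane carbon change along the route only where substituent priorities change.

**Route**

Step 1
Reactants: 1 prop-2-yn-1-ol
Product: 2 2-(tributylstannyl)prop-2-en-1-ol
Conditions: Bu3SnH, Mo(CO)3(CNt-Bu)3 (2 mol%), hydroquinone (cat.), THF, 55 °C
Reagents that add atoms: tributyltin hydride, CCCC[SnH](CCCC)CCCC
Why: Molybdenum-catalysed hydrostannation of a propargylic alcohol places tin on the internal alkyne carbon, which should give the 1,1-disubstituted vinylstannane.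

Step 2
Reactants: 2 2-(tributylstannyl)prop-2-en-1-ol
Product: 3 (R)-[2-(tributylstannyl)oxiran-2-yl]methanol
Conditions: Ti(Oi-Pr)4 (10 mol%), L-(+)-DIPT (12 mol%), t-BuOOH, 4 Å MS, CH2Cl2, −20 °C
Reagents that add atoms: tert-butyl hydroperoxide, CC(C)(C)OO
Why: Sharpless asymmetric epoxidation of a 2-substituted allylic alcohol; L-(+)-tartrate should deliver oxygen to the face that gives (S)-glycidol from allyl alcohol, and the product is named R only because tin outranks oxygen.

Step 3
Reactants: 3 (R)-[2-(tributylstannyl)oxiran-2-yl]methanol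
Product: 4 (S)-tributyl(2-{[(4-methoxybenzyl)oxy]methyl}oxiran-2-yl)stannane
Conditions: NaH, PMBCl, Bu4NI (cat.), THF/DMF, 0 °C → rt
Reagents that add atoms: 4-methoxybenzyl chloride, COc1ccc(CCl)cc1
Why: Williamson etherification of the primary alkoxide; no bond to the stereocentre is touched (the descriptor changes to S by priority only).

Step 4
Reactants: 5 4-bromo-3-hydroxybenzaldehyde
Product: 6 3-(allyloxy)-4-bromobenzaldehyde
Conditions: allyl bromide, K2CO3, DMF, rt
Reagents that add atoms: allyl bromide, C=CCBr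
Why: Williamson O-allylation of the acidic phenol; allyl is chosen because it can be removed at the end under neutral Pd(0) conditions.

Step 5
Reactants: 6 3-(allyloxy)-4-bromobenzaldehyde
Product: 7 [3-(allyloxy)-4-bromophenyl]methanol
Conditions: NaBH4, MeOH, 0 °C
Reagents that add atoms: none
Why: Borohydride reduction of the aldehyde; aryl bromide and allyl ether are inert.

Step 6
Reactants: 7 [3-(allyloxy)-4-bromophenyl]methanol
Product: 8 {[3-(allyloxy)-4-bromobenzyl]oxy}(tert-butyl)dimethylsilane
Conditions: TBSCl, imidazole, DMF, rt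
Reagents that add atoms: tert-butyldimethylsilyl chloride, CC(C)(C)[Si](C)(C)Cl
Why: Standard silylation of a primary benzylic alcohol.

Step 7
Reactants: 8 {[3-(allyloxy)-4-bromobenzyl]oxy}(tert-butyl)dimethylsilane
Product: 10 2-[2-(allyloxy)-4-({[tert-butyl(dimethyl)silyl]oxy}methyl)phenyl]-4,4,5,5-tetramethyl-1,3,2-dioxaborolane, via aryllithium 9 (not isolated)
Conditions: n-BuLi, THF, −78 °C; then i-PrOBpin, −78 °C → rt
Reagents that add atoms: 2-isopropoxy-4,4,5,5-tetramethyl-1,3,2-dioxaborolane, CC(C)OB1OC(C)(C)C(C)(C)O1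
Why: Bromine–lithium exchange and borylation of the aryllithium; the low temperature and immediate quench should prevent carbolithiation of the ortho allyl ether.

Step 8
Reactants: 4 (S)-tributyl(2-{[(4-methoxybenzyl)oxy]methyl}oxiran-2-yl)stannane; 10 2-[2-(allyloxy)-4-({[tert-butyl(dimethyl)silyl]oxy}methyl)phenyl]-4,4,5,5-tetramethyl-1,3,2-dioxaborolane
Product: 14 (2R)-2-[2-(allyloxy)-4-({[tert-butyl(dimethyl)silyl]oxy}methyl)phenyl]-3-[(4-methoxybenzyl)oxy]propane-1,2-diol, via oxiranyllithium 11 (not isolated), via lithium boronate complex 12 (not isolated), via silyloxy tertiary boronic ester 13 (not isolated)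
Conditions: 4, n-BuLi, THF, −95 °C, 10 min; 10, −95 → −78 °C; TMSOTf, −78 → 0 °C; then 2 M NaOH, 30% H2O2, THF/MeOH, 0 °C → rt
Reagents that add atoms: hydrogen peroxide, OO
Why: Tin–lithium exchange on 4 gives the configurationally stable oxiranyllithium 11 with retention, 11 adds to the boron of 10 with retention to give boronate 12, silylation of the oxirane oxygen then triggers a 1,2-shift of the aryl group from boron to the oxirane carbon anti to the breaking C–O bond (inversion at carbon), and oxidation of the C–B bond of 13 with retention (the TMS ether is hydrolysed in the basic work-up) should give 14. The closest known reaction type is the homologation of boronic esters with lithiated epoxides (1,2-metallate rearrangement with oxirane opening, then oxidation to a 1,2-diol), joined here to tin–lithium exchange as the known entry to non-stabilised oxiranyllithiums. No ring is closed in this step: the oxirane is opened, and its strain release together with Si–O bond formation drives the shift. The new fully substituted stereocentre is controlled only by the oxirane stereocentre of 4 through the sequence retention, retention, inversion, retention, which should give the R diol. The selectivity needed is that only the aryl group migrates and that it bonds through its boron-bearing carbon, which the substrate secures because the other boron substituents are pinacol oxygens and the site is fixed by boron ortho to the allyloxy group. Loss of boron and oxygen as an alkene from a β-oxido boronate should be avoided because the alkoxide is released already silylated.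

Step 9
Reactants: 14 (2R)-2-[2-(allyloxy)-4-({[tert-butyl(dimethyl)silyl]oxy}methyl)phenyl]-3-[(4-methoxybenzyl)oxy]propane-1,2-diol
Product: 16 (2R)-2-[2-(allyloxy)-4-({[tert-butyl(dimethyl)silyl]oxy}methyl)phenyl]-2-{[(4-methoxybenzyl)oxy]methyl}oxirane, via monotosylate 15 (not isolated)
Conditions: NaH (2.2 equiv), THF, 0 °C; then 1-tosylimidazole, 0 °C → rt
Reagents that add atoms: none
Why: Selective sulfonylation of the primary alkoxide and 3-exo-tet Williamson closure by the tertiary alkoxide should give the oxirane; the C–O bond at the stereocentre is not broken, so its configuration is kept.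

Step 10
Reactants: 16 (2R)-2-[2-(allyloxy)-4-({[tert-butyl(dimethyl)silyl]oxy}methyl)phenyl]-2-{[(4-methoxybenzyl)oxy]methyl}oxirane
Product: 17 {3-(allyloxy)-4-[(2R)-2-{[(4-methoxybenzyl)oxy]methyl}oxiran-2-yl]phenyl}methanol
Conditions: TBAF, THF, 0 °C
Reagents that add atoms: none
Why: Fluoride cleavage of the silyl ether at a stage where no ester is present; oxirane, PMB and allyl ethers are stable to it.

Step 11
Reactants: 17 {3-(allyloxy)-4-[(2R)-2-{[(4-methoxybenzyl)oxy]methyl}oxiran-2-yl]phenyl}methanol; 18 (R)-2-methylbutanoic acid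
Product: 19 3-(allyloxy)-4-[(2R)-2-{[(4-methoxybenzyl)oxy]methyl}oxiran-2-yl]benzyl (2R)-2-methylbutanoate
Conditions: DIC, DMAP (cat.), CH2Cl2, 0 °C → rt
Reagents that add atoms: none
Why: Steglich esterification of an unhindered benzylic alcohol; a simple α-alkyl acid should not epimerise under these mild conditions, so the R centre is carried in from 18.

Step 12
Reactants: 19 3-(allyloxy)-4-[(2R)-2-{[(4-methoxybenzyl)oxy]methyl}oxiran-2-yl]benzyl (2R)-2-methylbutanoate
Product: 20 3-(allyloxy)-4-[(2S)-2-(hydroxymethyl)oxiran-2-yl]benzyl (2R)-2-methylbutanoate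
Conditions: DDQ, CH2Cl2/pH 7 phosphate buffer, 0 °C
Reagents that add atoms: none
Why: Oxidative cleavage of the PMB ether under buffered, non-acidic conditions that the acid-sensitive benzylic oxirane, the ester and the allyl ether should tolerate (descriptor S by priority change only).

Step 13
Reactants: 20 3-(allyloxy)-4-[(2S)-2-(hydroxymethyl)oxiran-2-yl]benzyl (2R)-2-methylbutanoate
Product: 21 4-[(2R)-2-(acetoxymethyl)oxiran-2-yl]-3-(allyloxy)benzyl (2R)-2-methylbutanoate
Conditions: Ac2O, pyridine, DMAP (cat.), CH2Cl2, 0 °C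
Reagents that add atoms: acetic anhydride, CC(=O)OC(C)=O
Why: Acetylation of the only free hydroxyl; because the tertiary oxygen is already locked in the oxirane, no acyl migration is possible.

Step 14
Reactants: 21 4-[(2R)-2-(acetoxymethyl)oxiran-2-yl]-3-(allyloxy)benzyl (2R)-2-methylbutanoate
Product: 22 4-[(2R)-2-(acetoxymethyl)oxiran-2-yl]-3-hydroxybenzyl (2R)-2-methylbutanoate
Conditions: Pd(PPh3)4 (5 mol%), morpholine, THF, rt; crude phenol used at once
Reagents that add atoms: none
Why: Tsuji–Trost-type deallylation: Pd(0) ionises the aryl allyl ether and morpholine captures the allyl group, under near-neutral conditions in which the non-allylic oxirane and the esters should survive.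

Step 15
Reactants: 22 4-[(2R)-2-(acetoxymethyl)oxiran-2-yl]-3-hydroxybenzyl (2R)-2-methylbutanoate; 23 angelic acid
Product: 25 4-[(2R)-2-(acetoxymethyl)oxiran-2-yl]-3-{[(2Z)-2-methylbut-2-enoyl]oxy}benzyl (2R)-2-methylbutanoate (CNP0256757.1), via mixed anhydride 24 (not isolated)
Conditions: 23, 2,4,6-trichlorobenzoyl chloride, Et3N, toluene, rt; then 22, Et3N, 0 °C → rt (no DMAP)
Reagents that add atoms: none
Why: Yamaguchi-type mixed-anhydride acylation: the phenoxide should attack the less hindered angeloyl carbonyl, and leaving out a nucleophilic catalyst should keep the Z geometry.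

**Compound list**
1 | prop-2-yn-1-ol (propargyl alcohol) | C#CCO | starting material
2 | 2-(tributylstannyl)prop-2-en-1-ol | C=C(CO)[Sn](CCCC)(CCCC)CCCC | intermediate
3 | (R)-[2-(tributylstannyl)oxiran-2-yl]methanol | OC[C@@]1([Sn](CCCC)(CCCC)CCCC)CO1 | intermediate
4 | (S)-tributyl(2-{[(4-methoxybenzyl)oxy]methyl}oxiran-2-yl)stannane | COc1ccc(COC[C@@]2([Sn](CCCC)(CCCC)CCCC)CO2)cc1 | intermediate
5 | 4-bromo-3-hydroxybenzaldehyde | O=Cc1ccc(Br)c(O)c1 | starting material
6 | 3-(allyloxy)-4-bromobenzaldehyde | C=CCOc1cc(C=O)ccc1Br | intermediate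
7 | [3-(allyloxy)-4-bromophenyl]methanol | C=CCOc1cc(CO)ccc1Br | intermediate
8 | {[3-(allyloxy)-4-bromobenzyl]oxy}(tert-butyl)dimethylsilane | C=CCOc1cc(CO[Si](C)(C)C(C)(C)C)ccc1Br | intermediate
9 | [2-(allyloxy)-4-({[tert-butyl(dimethyl)silyl]oxy}methyl)phenyl]lithium | C=CCOc1cc(CO[Si](C)(C)C(C)(C)C)ccc1[Li] | intermediate
10 | 2-[2-(allyloxy)-4-({[tert-butyl(dimethyl)silyl]oxy}methyl)phenyl]-4,4,5,5-tetramethyl-1,3,2-dioxaborolane | C=CCOc1cc(CO[Si](C)(C)C(C)(C)C)ccc1B1OC(C)(C)C(C)(C)O1 | intermediate
11 | (R)-(2-{[(4-methoxybenzyl)oxy]methyl}oxiran-2-yl)lithium (same spatial arrangement as 4) | [Li][C@]1(COCc2ccc(OC)cc2)CO1 | intermediate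
12 | lithium [2-(allyloxy)-4-({[tert-butyl(dimethyl)silyl]oxy}methyl)phenyl][(2R)-2-{[(4-methoxybenzyl)oxy]methyl}oxiran-2-yl](pinacolato)borate | [Li+].C=CCOc1cc(CO[Si](C)(C)C(C)(C)C)ccc1[B-]1([C@]2(COCc3ccc(OC)cc3)CO2)OC(C)(C)C(C)(C)O1 | intermediate
13 | 2-{(2R)-2-[2-(allyloxy)-4-({[tert-butyl(dimethyl)silyl]oxy}methyl)phenyl]-1-[(4-methoxybenzyl)oxy]-3-[(trimethylsilyl)oxy]propan-2-yl}-4,4,5,5-tetramethyl-1,3,2-dioxaborolane | C=CCOc1cc(CO[Si](C)(C)C(C)(C)C)ccc1[C@@](B1OC(C)(C)C(C)(C)O1)(CO[Si](C)(C)C)COCc1ccc(OC)cc1 | intermediate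
14 | (2R)-2-[2-(allyloxy)-4-({[tert-butyl(dimethyl)silyl]oxy}methyl)phenyl]-3-[(4-methoxybenzyl)oxy]propane-1,2-diol | C=CCOc1cc(CO[Si](C)(C)C(C)(C)C)ccc1[C@@](O)(CO)COCc1ccc(OC)cc1 | intermediate
15 | (2S)-2-[2-(allyloxy)-4-({[tert-butyl(dimethyl)silyl]oxy}methyl)phenyl]-2-hydroxy-3-[(4-methoxybenzyl)oxy]propyl 4-methylbenzenesulfonate | C=CCOc1cc(CO[Si](C)(C)C(C)(C)C)ccc1[C@@](O)(COS(=O)(=O)c1ccc(C)cc1)COCc1ccc(OC)cc1 | intermediate
16 | (2R)-2-[2-(allyloxy)-4-({[tert-butyl(dimethyl)silyl]oxy}methyl)phenyl]-2-{[(4-methoxybenzyl)oxy]methyl}oxirane | C=CCOc1cc(CO[Si](C)(C)C(C)(C)C)ccc1[C@]1(COCc2ccc(OC)cc2)CO1 | intermediate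
17 | {3-(allyloxy)-4-[(2R)-2-{[(4-methoxybenzyl)oxy]methyl}oxiran-2-yl]phenyl}methanol | C=CCOc1cc(CO)ccc1[C@]1(COCc2ccc(OC)cc2)CO1 | intermediate
18 | (R)-2-methylbutanoic acid | CC[C@@H](C)C(=O)O | starting material
19 | 3-(allyloxy)-4-[(2R)-2-{[(4-methoxybenzyl)oxy]methyl}oxiran-2-yl]benzyl (2R)-2-methylbutanoate | C=CCOc1cc(COC(=O)[C@H](C)CC)ccc1[C@]1(COCc2ccc(OC)cc2)CO1 | intermediate
20 | 3-(allyloxy)-4-[(2S)-2-(hydroxymethyl)oxiran-2-yl]benzyl (2R)-2-methylbutanoate | C=CCOc1cc(COC(=O)[C@H](C)CC)ccc1[C@]1(CO)CO1 | intermediate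
21 | 4-[(2R)-2-(acetoxymethyl)oxiran-2-yl]-3-(allyloxy)benzyl (2R)-2-methylbutanoate | C=CCOc1cc(COC(=O)[C@H](C)CC)ccc1[C@]1(COC(C)=O)CO1 | intermediate
22 | 4-[(2R)-2-(acetoxymethyl)oxiran-2-yl]-3-hydroxybenzyl (2R)-2-methylbutanoate | Oc1cc(COC(=O)[C@H](C)CC)ccc1[C@]1(COC(C)=O)CO1 | intermediate
23 | angelic acid, (Z)-2-methylbut-2-enoic acid | C/C=C(/C)C(=O)O | starting material
24 | (Z)-2-methylbut-2-enoic 2,4,6-trichlorobenzoic anhydride | C/C=C(/C)C(=O)OC(=O)c1c(Cl)cc(Cl)cc1Cl | intermediate
25 | 4-[(2R)-2-(acetoxymethyl)oxiran-2-yl]-3-{[(2Z)-2-methylbut-2-enoyl]oxy}benzyl (2R)-2-methylbutanoate (CNP0256757.1) | C/C=C(/C)C(=O)Oc1cc(COC(=O)[C@H](C)CC)ccc1[C@]1(COC(C)=O)CO1 | target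

**Step count and risks**
Total steps: 15 (steps 1–3 make fragment 4, steps 4–7 make fragment 10, steps 8–15 are the joined sequence).
Longest linear sequence: 12 steps (5 → 6 → 7 → 8 → 10 → 14 → 16 → 17 → 19 → 20 → 21 → 22 → 25).

Most likely to fail, with fallbacks:

1. Step 8. The oxiranyllithium may decompose by α-elimination before it is captured; boronate formation at the ortho-substituted boron may be slow or reversible; and the rearranged boronate may lose boron and oxygen instead of being oxidised. The fallback sets out from 10 and returns at 16, replacing steps 8 and 9 by known chemistry. Suzuki–Miyaura coupling of 10 with 2-bromoprop-2-en-1-ol (Pd(dppf)Cl2, K2CO3, dioxane/H2O, 80 °C) should give 2-[2-(allyloxy)-4-({[tert-butyl(dimethyl)silyl]oxy}methyl)phenyl]prop-2-en-1-ol F1. Sharpless asymmetric epoxidation of F1 (Ti(Oi-Pr)4, L-(+)-DIPT, t-BuOOH, 4 Å MS, CH2Cl2, −20 °C) should then give {(2S)-2-[2-(allyloxy)-4-({[tert-butyl(dimethyl)silyl]oxy}methyl)phenyl]oxiran-2-yl}methanol F2, the stereocentre now being set by the tartrate. Etherification of F2 (NaH, PMBCl, Bu4NI, THF/DMF, 0 °C) gives 16.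

2. Step 2. The C–Sn bond may be cleaved oxidatively or protolytically under the Lewis-acidic peroxide conditions, and facial selectivity may be poor next to the bulky stannyl group. The fallback sets out from 2 and returns at 3, replacing asymmetric catalysis by resolution. Neutral epoxidation of 2 with dimethyldioxirane (acetone, 0 °C) should give racemic [2-(tributylstannyl)oxiran-2-yl]methanol F3. Acylation with (1S)-camphanic chloride (pyridine, DMAP, CH2Cl2) and chromatographic separation of the two diastereomers should give [(2S)-2-(tributylstannyl)oxiran-2-yl]methyl (1S,4R)-4,7,7-trimethyl-3-oxo-2-oxabicyclo[2.2.1]heptane-1-carboxylate F4, which has the spatial arrangement of 3. Methanolysis (K2CO3, MeOH, 0 °C) releases 3.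

3. Step 15. The angeloyl group may isomerise from Z to E by addition–elimination at the activated acyl stage, and a slow acylation leaves time for the free phenol to open the neighbouring oxirane. The fallback sets out from 22 and returns at 25, building the Z alkene under kinetic control instead of transferring it. Steglich acylation of 22 with 2-[bis(2,2,2-trifluoroethoxy)phosphoryl]propanoic acid (DIC, DMAP cat., CH2Cl2, 0 °C) should give 4-[(2R)-2-(acetoxymethyl)oxiran-2-yl]-3-({2-[bis(2,2,2-trifluoroethoxy)phosphoryl]propanoyl}oxy)benzyl (2R)-2-methylbutanoate F5 (both epimers at the phosphonate carbon are usable). Still–Gennari olefination of F5 with acetaldehyde (KHMDS 1.0 equiv, 18-crown-6, THF, −78 °C) should give the Z enoate 25.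

**Further compounds**
F1 | step 8 | 2-[2-(allyloxy)-4-({[tert-butyl(dimethyl)silyl]oxy}methyl)phenyl]prop-2-en-1-ol | C=CCOc1cc(CO[Si](C)(C)C(C)(C)C)ccc1C(=C)CO
F2 | step 8 | {(2S)-2-[2-(allyloxy)-4-({[tert-butyl(dimethyl)silyl]oxy}methyl)phenyl]oxiran-2-yl}methanol | C=CCOc1cc(CO[Si](C)(C)C(C)(C)C)ccc1[C@]1(CO)CO1
F3 | step 2 | racemic [2-(tributylstannyl)oxiran-2-yl]methanol | OCC1([Sn](CCCC)(CCCC)CCCC)CO1
F4 | step 2 | [(2S)-2-(tributylstannyl)oxiran-2-yl]methyl (1S,4R)-4,7,7-trimethyl-3-oxo-2-oxabicyclo[2.2.1]heptane-1-carboxylate | O=C(OC[C@@]1([Sn](CCCC)(CCCC)CCCC)CO1)[C@@]12CC[C@@](C)(C(=O)O1)C2(C)C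
F5 | step 15 | 4-[(2R)-2-(acetoxymethyl)oxiran-2-yl]-3-({2-[bis(2,2,2-trifluoroethoxy)phosphoryl]propanoyl}oxy)benzyl (2R)-2-methylbutanoate | CC(C(=O)Oc1cc(COC(=O)[C@H](C)CC)ccc1[C@]1(COC(C)=O)CO1)P(=O)(OCC(F)(F)F)OCC(F)(F)F
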